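The quinone ring atoms are numbered C1(=O), C2(OH), C3(docosyl), C4(=O), C5(OMe), C6(H). The route exploits the para relationship of C1 and C4 in this fully differentiated six-membered ring. C4 is traced to a methoxycarbene carbon, C5=C6 to its 1-methoxyvinyl group, C1 to a chromium-bound CO, and C2–C3 to a docosyl alkyne whose boron marks the future hydroxyl. One Dötz benzannulation makes C3–C4, C1–C2 and C1–C6 and closes the ring with all four heteroatom sites in place. Its precursors are the pentacarbonylchromium carbene complex and the tetracos-1-ynyl boronate. The boronate is carried as the tetrahedral MIDA ester so that boron acts purely as the large alkyne substituent. Cerium(IV) oxidation and C–B oxidation finish the quinone.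

Key step: step 4

Assumption: the target has no stereocentre and no configurable double bond, so it is achiral and no step has to set or preserve configuration.

Design remark: a pinacol ester is not used on boron in the key step.
- A planar dioxaborolane is sterically small and π-acidic. To the best of recollection, precedent places such alkynylboronates, like stannylalkynes, with the metalloid beside the carbene-derived carbon.
- That orientation would lead here to the 2-hydroxy-6-methoxy isomer.
- Only the spectator ligand on boron is changed. The C–B skeletons of the alkyne and the arene, and the three bonds formed, stay the same.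

Step 1
Reactants: 1 methyl vinyl ether; 2 chromium hexacarbonyl
Product: 5 pentacarbonyl[methoxy(1-methoxyvinyl)carbene]chromium(0), via 1-methoxyvinyllithium 3 (not isolated), via lithium acylchromate 4 (not isolated)
Conditions: t-BuLi, THF/pentane, −78 → 0 °C; 2, THF, 0 °C → rt; Me3OBF4, CH2Cl2, 0 °C
Reagents that add atoms: trimethyloxonium tetrafluoroborate, C[O+](C)C.F[B-](F)(F)F
Why: Fischer carbene synthesis, in which the α-lithiated enol ether adds to a CO ligand of 2 and the hard oxonium salt methylates the acylate oxygen of 4; the sequence is routine for lithiated cyclic and acyclic enol ethers, and 5 should be kept cold under argon and used promptly because its vinyl terminus is unsubstituted.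

Step 2
Reactants: 6 1-bromodocosane; 7 lithium acetylide–ethylenediamine complex
Product: 8 tetracos-1-yne
Conditions: DMSO/THF, 10 °C → rt
Reagents that add atoms: none
Why: SN2 alkylation of a monolithium acetylide by an unhindered primary bromide, with the diamine suppressing disproportionation to dilithium acetylide and THF keeping the waxy bromide in solution.

Step 3
Reactants: 8 tetracos-1-yne; 9 triisopropyl borate; 10 N-methyliminodiacetic acid (MIDA)
Product: 13 tetracos-1-ynyl MIDA boronate, via lithium tetracosynide 11 (not isolated), via lithium alkynyltriisopropoxyborate 12 (not isolated)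
Conditions: n-BuLi, THF, 0 °C; 9, −40 °C → rt; cannulated into 10, DMSO, 115 °C (THF distilled off)
Reagents that add atoms: none
Why: deprotonation of the terminal alkyne, capture by the borate ester and transligation of ate complex 12 with MIDA in hot DMSO is the established entry to alkynyl MIDA boronates; the fragile free alkynylboronic acid is never exposed, and 13 should be an air-stable, chromatographable solid.

Step 4
Reactants: 5 pentacarbonyl[methoxy(1-methoxyvinyl)carbene]chromium(0); 13 tetracos-1-ynyl MIDA boronate
Product: 15 3-docosyl-4,5-dimethoxy-2-(MIDA-boryl)phenol, via tricarbonylchromium arene complex 14 (not isolated)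
Conditions: THF (0.1 M), argon, 55 °C; then air, THF/MeCN, rt
Reagents that add atoms: none
Why: Proposed new method: the Dötz benzannulation has not been run on an alkynyl MIDA boronate; the closest known reactions are the benzannulations of alkenyl(methoxy)carbene chromium complexes with pinacol alkynylboronates and with 1-silylalkynes. Thermal loss of a cis CO from 5 lets 13 bind, the alkyne inserts into the Cr=C4 bond to give an η1:η3-vinylcarbene (C3–C4), a CO ligand migrates onto the new carbene carbon to give an η4-vinylketene (C1–C2), and a 6π electrocyclisation onto the vinyl CH2 (C1–C6) followed by enolisation closes the single ring as the arene, first bound to Cr(CO)3 in 14 and then freed by air. The selectivity required is regiochemical: the bond to the carbene carbon must form at the docosyl-bearing alkyne carbon, leaving boron on the carbon that takes up CO. Planar, π-acidic dioxaborolanes and stannyl groups favour the reverse sense, so boron is made tetrahedral: the MIDA cage has no empty p orbital to polarise the triple bond or to interact with a CO ligand, and it is much larger than the chain CH2, so it should avoid the crowded position beside the carbene carbon as silyl groups do. No stereocentre is created, and preference for the phenol over five-membered-ring products is the normal behaviour of alkenyl methoxycarbene chromium complexes in THF.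

Step 5
Reactants: 15 3-docosyl-4,5-dimethoxy-2-(MIDA-boryl)phenol
Product: 16 3-docosyl-5-methoxy-1,4-benzoquinon-2-yl MIDA boronate
Conditions: (NH4)2Ce(NO3)6 (2.2 equiv), MeCN/CH2Cl2/H2O, 0 °C
Reagents that add atoms: water, O
Why: cerium(IV) oxidative demethylation of a 4-methoxyphenol, in which two one-electron oxidations, water attack at C4 and loss of methanol give the para-quinone; the C5 methoxy group has no para oxygen partner and stays, and the tetrahedral MIDA boronate is inert to acidic oxidants.

Step 6
Reactants: 16 3-docosyl-5-methoxy-1,4-benzoquinon-2-yl MIDA boronate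
Product: 18 3-docosyl-2-hydroxy-5-methoxy-1,4-benzoquinone (target), via quinonylboronic acid 17 (not isolated)
Conditions: NaBO3·4H2O, THF/H2O, 0 °C → rt; then 1 M HCl
Reagents that add atoms: sodium perborate (used as the tetrahydrate), [Na+].[Na+].O[B-]1(O)OO[B-](O)(O)OO1
Why: mild aqueous base opens the MIDA cage and perborate oxidises the freed boronic acid 17 at once (ipso-hydroxylation by peroxide addition to boron and 1,2-shift of C2 from boron to oxygen), and the acidic hydroxyquinone is then protected as its anion against further nucleophilic attack until the acidic work-up.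

Compound list
1 | methyl vinyl ether | COC=C | starting material
2 | chromium hexacarbonyl | O=C=[Cr](=C=O)(=C=O)(=C=O)(=C=O)=C=O | starting material
3 | 1-methoxyvinyllithium | [Li]C(=C)OC | intermediate
4 | lithium pentacarbonyl(2-methoxyacryloyl)chromate | [Li+].[O-]C(C(=C)OC)=[Cr](=C=O)(=C=O)(=C=O)(=C=O)=C=O | intermediate
5 | pentacarbonyl[methoxy(1-methoxyvinyl)carbene]chromium(0) | COC(C(=C)OC)=[Cr](=C=O)(=C=O)(=C=O)(=C=O)=C=O | intermediate
6 | 1-bromodocosane | CCCCCCCCCCCCCCCCCCCCCCBr | starting material
7 | lithium acetylide–ethylenediamine complex | [Li]C#C.NCCN | starting material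
8 | tetracos-1-yne | CCCCCCCCCCCCCCCCCCCCCCC#C | intermediate
9 | triisopropyl borate | CC(C)OB(OC(C)C)OC(C)C | starting material
10 | N-methyliminodiacetic acid (MIDA) | CN(CC(=O)O)CC(=O)O | starting material
11 | lithium tetracos-1-ynide | CCCCCCCCCCCCCCCCCCCCCCC#C[Li] | intermediate
12 | lithium triisopropoxy(tetracos-1-ynyl)borate | [Li+].CCCCCCCCCCCCCCCCCCCCCCC#C[B-](OC(C)C)(OC(C)C)OC(C)C | intermediate
13 | 6-methyl-2-(tetracos-1-yn-1-yl)-1,3,6,2-dioxazaborocane-4,8-dione (tetracos-1-ynyl MIDA boronate) | CCCCCCCCCCCCCCCCCCCCCCC#C[B-]12OC(=O)C[N+]1(C)CC(=O)O2 | intermediate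
14 | tricarbonyl(η6-arene)chromium complex of 15 (η6 bonding written as a dot) | CCCCCCCCCCCCCCCCCCCCCCc1c(OC)c(OC)cc(O)c1[B-]23OC(=O)C[N+]2(C)CC(=O)O3.[Cr](=C=O)(=C=O)=C=O | intermediate
15 | 2-(2-docosyl-6-hydroxy-3,4-dimethoxyphenyl)-6-methyl-1,3,6,2-dioxazaborocane-4,8-dione (3-docosyl-4,5-dimethoxy-2-(MIDA-boryl)phenol) | CCCCCCCCCCCCCCCCCCCCCCc1c(OC)c(OC)cc(O)c1[B-]23OC(=O)C[N+]2(C)CC(=O)O3 | intermediate
16 | 2-(2-docosyl-4-methoxy-3,6-dioxocyclohexa-1,4-dien-1-yl)-6-methyl-1,3,6,2-dioxazaborocane-4,8-dione | CCCCCCCCCCCCCCCCCCCCCCC1=C([B-]23OC(=O)C[N+]2(C)CC(=O)O3)C(=O)C=C(OC)C1=O | intermediate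
17 | (2-docosyl-4-methoxy-3,6-dioxocyclohexa-1,4-dien-1-yl)boronic acid | CCCCCCCCCCCCCCCCCCCCCCC1=C(B(O)O)C(=O)C=C(OC)C1=O | intermediate
18 | 3-docosyl-2-hydroxy-5-methoxy-1,4-benzoquinone (achiral) | CCCCCCCCCCCCCCCCCCCCCCC1=C(O)C(=O)C=C(OC)C1=O | target

Total step count: 6. Longest linear sequence: 5 steps (steps 2, 3, 4, 5, 6, from 6 to 18).

Steps most likely to fail

1. Step 4.
- What may go wrong: the alkyne may insert in the reverse sense if σ(C–B) hyperconjugation outweighs the bulk of the cage. The hindered alkyne may be taken up so slowly that the carbene complex decomposes first. The sequence may also stall at the vinylketene stage.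
- Check before going on: the orientation in 15 should be confirmed by an NOE between the C3 benzylic CH2 and the C4 methoxy group.
- Fallback (known chemistry): it sets out from 6 and returns at 18. Commercial 1,2,4,5-tetramethoxybenzene is lithiated (n-BuLi, THF/DMPU) and alkylated with 6 to give 3-docosyl-1,2,4,5-tetramethoxybenzene F1. Cerium(IV) oxidation gives 3-docosyl-2,5-dimethoxy-1,4-benzoquinone F2. Controlled acid hydrolysis (70% HClO4, dioxane, rt) removes the methoxy group that the chain twists out of conjugation and delivers 18.

2. Step 6.
- What may go wrong: while the MIDA cage is opening, hydroxide or hydroperoxide may attack the still neutral methoxyquinone. This would cause addition–elimination at C5 or epoxidation. The freed boronic acid may also protodeboronate before it is oxidised.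
- Fallback: it sets out from 15 and returns at 18. Ligand exchange (pinacol, NaHCO3, MeOH, 45 °C) gives 3-docosyl-4,5-dimethoxy-2-(4,4,5,5-tetramethyl-1,3,2-dioxaborolan-2-yl)phenol F3. Cerium(IV) oxidation gives 3-docosyl-5-methoxy-2-(4,4,5,5-tetramethyl-1,3,2-dioxaborolan-2-yl)-1,4-benzoquinone F4. This Lewis-acidic sp2 boronate is oxidised with anhydrous trimethylamine N-oxide in CH2Cl2, free of water and hydroxide, and a mildly acidic work-up gives 18.

3. Step 1.
- What may go wrong: the unsubstituted vinyl terminus may polymerise, and material may be lost during methylation and work-up of the crude lithium acylate.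
- Fallback: it sets out from 4 and returns at 5. Cation exchange with Me4NBr in water gives the storable tetramethylammonium pentacarbonyl(2-methoxyacryloyl)chromate F5. Acetyl bromide (CH2Cl2, −40 °C) converts it into pentacarbonyl[acetoxy(1-methoxyvinyl)carbene]chromium(0) F6. Methanolysis at low temperature then gives 5 immediately before step 4.

Further compounds
F1 | step 4 | 3-docosyl-1,2,4,5-tetramethoxybenzene | CCCCCCCCCCCCCCCCCCCCCCc1c(OC)c(OC)cc(OC)c1OC
F2 | step 4 | 3-docosyl-2,5-dimethoxy-1,4-benzoquinone | CCCCCCCCCCCCCCCCCCCCCCC1=C(OC)C(=O)C=C(OC)C1=O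
F3 | step 6 | 3-docosyl-4,5-dimethoxy-2-(4,4,5,5-tetramethyl-1,3,2-dioxaborolan-2-yl)phenol | CCCCCCCCCCCCCCCCCCCCCCc1c(OC)c(OC)cc(O)c1B2OC(C)(C)C(C)(C)O2
F4 | step 6 | 3-docosyl-5-methoxy-2-(4,4,5,5-tetramethyl-1,3,2-dioxaborolan-2-yl)-1,4-benzoquinone | CCCCCCCCCCCCCCCCCCCCCCC1=C(B2OC(C)(C)C(C)(C)O2)C(=O)C=C(OC)C1=O
F5 | step 1 | tetramethylammonium pentacarbonyl(2-methoxyacryloyl)chromate | C[N+](C)(C)C.[O-]C(C(=C)OC)=[Cr](=C=O)(=C=O)(=C=O)(=C=O)=C=O
F6 | step 1 | pentacarbonyl[acetoxy(1-methoxyvinyl)carbene]chromium(0) | CC(=O)OC(C(=C)OC)=[Cr](=C=O)(=C=O)(=C=O)(=C=O)=C=O
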